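**Plan**

1. Numbering: ring A is the 5,7-dioxygenated lactone (O1, C2–C8a), ring B the tetraoxygenated lactone (primed atoms), rings C and D the 4-oxyphenyl groups on C4 and C4'. Retrosynthetic cuts, in order: the eight O–H bonds (methyl and silyl ethers); the ring A carbonyl (back to a lactol acylal); ring B at C3'–C4' and O1'–C8a'; the C3–C3' bond (alkylation); the C4–aryl bond (conjugate arylation of a coumarin).
2. Forward: coumarin 1 → C4 aryl → C3 acetate arm → temporary cis-fused γ-lactone acetal (C2 at lactol level, tied to the C2' carboxyl) → ring B by a formal [3+3] annulation with a quinone benzhydryl acetate → ring A carbonyl restored → phenols freed.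
3. Enabling feature: the oxygens on C5' and C8' of ring B are para, so ring B can be carried as a 2,3-dimethoxy-1,4-benzoquinone whose only CH (C8a') accepts the carboxyl oxygen O1'. C4' is benzylic to the 4-oxygenated ring D and ionises, so C4'/C8a' is a 1,3-dielectrophile matching the O1'–C2'–C3' enol carboxylate.
4. Stereochemistry: C4 by rhodium catalysis; C3 by kinetic protonation anti to the C4 aryl (cis); C3' and C4' both in the key step, relayed from C3/C4 through the convex face of the bicyclic template and an open synclinal transition state. Both lactones are the kinetic 3,4-cis isomers, so no base is used after step 5.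

Key step: step 9

**Route**

Step 1
Reactants: 1 5,7-dimethoxycoumarin; 2 4-methoxyphenylboronic acid
Product: 3 (4R)-5,7-dimethoxy-4-(4-methoxyphenyl)chroman-2-one
Conditions: Rh(acac)(C2H4)2 (monovalent rhodium, 3 mol %), (R)-SEGPHOS (3.3 mol %; the ligand antipode that leads to the 4R series), 2 (5 equiv), dioxane/H2O 10:1, 60 °C
Reagents that add atoms: none
Why: Hayashi–Miyaura asymmetric 1,4-addition, in which the aryl–rhodium species adds to C4 on the enantioface selected by the bisphosphine and the rhodium enolate is protonated by water, so C4 (R) is the one stereocentre set by catalysis.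

Step 2
Reactants: 3 (4R)-lactone; 4 ethyl bromoacetate
Product: 5 ethyl 2-[(3S,4R)-5,7-dimethoxy-4-(4-methoxyphenyl)-2-oxochroman-3-yl]acetate (3,4-trans)
Conditions: LiN(SiMe3)2, THF, −78 °C; 4, −78 → −40 °C
Reagents that add atoms: none
Why: Lactone enolate alkylation (SN2), in which the electrophile should enter anti to the pseudoaxial C4 aryl group and give the trans lactone, whose C3 configuration is corrected in step 3.

Step 3
Reactants: 5 trans ester
Product: 6 ethyl 2-[(3R,4R)-5,7-dimethoxy-4-(4-methoxyphenyl)-2-oxochroman-3-yl]acetate (3,4-cis)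
Conditions: LiN(SiMe3)2 (1.1 equiv), THF, −78 °C; 2,6-di-tert-butylphenol, −78 °C; aq. NH4Cl
Reagents that add atoms: none
Why: Epimerisation by kinetic protonation, in which the amide base removes only the more acidic lactone α-hydrogen (not the ethyl ester CH2) and the hindered phenol protonates the planar C3 enolate anti to the pseudoaxial C4 aryl group, which should place the side chain cis to the aryl group.

Step 4
Reactants: 6 cis ester
Product: 8 (3aR,4R,9aR)-5,7-dimethoxy-4-(4-methoxyphenyl)-3,3a,4,9a-tetrahydro-2H-furo[2,3-b]chromen-2-one (cis-fused lactone acetal; H3a, H4 and H9a on one face), via lactol 7 (not isolated)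
Conditions: iBu2AlH (1.05 equiv), CH2Cl2, −78 °C; aq. KNaC4H4O6; pyridinium p-toluenesulfonate (cat.), benzene, 4 Å sieves, 23 °C
Reagents that add atoms: none
Why: Partial reduction of the more electrophilic aryl lactone to the lactol, then acid-catalysed γ-lactonisation of the lactol hydroxyl onto the ethyl ester, gives the strongly preferred cis-fused acylal; this temporary ring removes the acidity of H3 and holds C3 and C3' in a rigid bicycle.

Step 5
Reactants: 8 lactone acetal
Product: 9 tert-butyl{[(3aS,4R,9aR)-5,7-dimethoxy-4-(4-methoxyphenyl)-3a,9a-dihydro-4H-furo[2,3-b]chromen-2-yl]oxy}dimethylsilane (silyl ketene acetal; used crude)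
Conditions: LiN(iPr)2, THF, −78 °C; tBuMe2SiCl, DMPU, −78 → 0 °C; pentane, filtration, concentration under argon
Reagents that add atoms: tert-butyldimethylsilyl chloride, CC(C)(C)[Si](C)(C)Cl
Why: Kinetic enolisation of the γ-lactone at its only acidic site (the C3' methylene) and O-silylation of the enolate give the cyclic silyl ketene acetal without touching a stereocentre.

Step 6
Reactants: 10 1,2,3,4-tetramethoxybenzene; 11 4-methoxybenzaldehyde
Product: 12 (4-methoxyphenyl)(2,3,4,5-tetramethoxyphenyl)methanol (racemic)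
Conditions: n-BuLi, TMEDA, THF, 0 °C; 11, −78 → 0 °C; aq. NH4Cl
Reagents that add atoms: none
Why: Directed ortho-lithiation next to a methoxy group and 1,2-addition of the aryllithium to the aldehyde form the C4'–C4a' bond; the carbinol centre is racemic because it is planarised in step 9.

Step 7
Reactants: 12 carbinol
Product: 13 (4-methoxyphenyl)(2,3,4,5-tetramethoxyphenyl)methyl acetate (racemic)
Conditions: Ac2O, pyridine, DMAP (cat.), CH2Cl2, 0 °C
Reagents that add atoms: acetic anhydride, CC(=O)OC(C)=O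
Why: DMAP-catalysed O-acetylation installs the leaving group for the later ionisation and makes the benzylic position less oxidisable.

Step 8
Reactants: 13 acetate
Product: 14 (4,5-dimethoxy-3,6-dioxocyclohexa-1,4-dien-1-yl)(4-methoxyphenyl)methyl acetate (racemic quinone)
Conditions: (NH4)2Ce(NO3)6 (2.5 equiv), MeCN/H2O 2:1, 0 °C, 15 min
Reagents that add atoms: water, O
Why: Oxidative demethylation by tetravalent cerium of the two para-related methoxy groups (on C5' and C8') of the most electron-rich ring should give the 2,3-dimethoxy-1,4-benzoquinone and leave the anisyl ring and the acetate alone.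

Step 9
Reactants: 9 silyl ketene acetal; 14 quinone acetate
Product: 17 (3S,3'S,4R,4'R)-5',8'-bis(tert-butyldimethylsilyloxy)-5,6',7,7'-tetramethoxy-4,4'-bis(4-methoxyphenyl)-2'-oxo-[3,3'-bichroman]-2-yl acetate (C2 epimers), via benzhydrylated quinone lactone acetal 15 (not isolated), via monosilyl hydroquinone acetate 16 (not isolated)
Conditions: 14, tBuMe2SiOTf (1.3 equiv), 2,6-di-tert-butyl-4-methylpyridine (1.5 equiv), CH2Cl2, −78 °C; 9 (1.2 equiv) added slowly; −78 → 0 °C; aq. NaHCO3
Reagents that add atoms: tert-butyldimethylsilyl trifluoromethanesulfonate, CC(C)(C)[Si](C)(C)OS(=O)(=O)C(F)(F)F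
Why: Proposed new method: the silyl triflate ionises the benzylic acetate of 14 to a cation stabilised by the 4-methoxyphenyl ring, which the ketene acetal attacks at C3' (closest known type: Mukaiyama-type SN1 benzhydrylation of a silyl ketene acetal) to give 15, whose lactone carbonyl oxygen then adds to C8a' of the silyl-activated quinone (closest known type: intramolecular Thiele–Winter acyloxylation of a quinone) while the acylal C2–O bond fragments, the acetate returns to C2, the silyl group ends on O5' and enolisation aromatises ring B to 16, which the excess triflate silylates at O8'. Ring B closes by a 6-endo-trig conjugate addition of oxygen, the C–C bond being formed intermolecularly beforehand. C3' is controlled by the cis-fused bicycle, since the cation approaches the convex face anti to C4, whose aryl group lies over the concave face, which gives the trans relation of C4 and C4' on the five-membered ring (3'S). C4' is controlled by simple diastereoselection in an open synclinal transition state that places the twisted quinonyl group anti to the ketene acetal C=C, the C4' hydrogen over the five-membered ring and the flat anisyl group over the silyloxy terminus (4'R, H3'/H4' cis in ring B). The step needs site selectivity for the cation over the quinone carbons, which the far higher electrophilicity of the benzhydryl cation at −78 °C should secure, and regioselectivity in the oxygen addition, which is secured because C8a' is the only quinone CH and the only position closing a six-membered ring.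

Step 10
Reactants: 17 anomeric acetate
Product: 19 (3S,3'S,4R,4'R)-5',8'-bis(tert-butyldimethylsilyloxy)-5,6',7,7'-tetramethoxy-4,4'-bis(4-methoxyphenyl)-[3,3'-bichromane]-2,2'-dione, via lactol 18 (not isolated)
Conditions: 1 M HCl, THF, 23 °C; Dess–Martin periodinane, NaHCO3, CH2Cl2, 0 → 23 °C
Reagents that add atoms: water, O
Why: Acid hydrolysis of the glycosyl-acetate-like anomeric acetate (any lactol already formed in step 9 converges here) and periodinane oxidation of the lactol restore the ring A lactone without base, so C3 and C3' should not epimerise, and the silyl ethers shield the hydroquinone from the oxidant.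

Step 11
Reactants: 19 bis-lactone
Product: 21 (3S,3'S,4R,4'R)-5,5',6',7,7',8'-hexahydroxy-4,4'-bis(4-hydroxyphenyl)-[3,3'-bichromane]-2,2'-dione (CNP0064734.1), via hydroquinone 20 (not isolated)
Conditions: HF·pyridine, THF, 0 °C; concentration; BBr3 (12 equiv), CH2Cl2, −78 → 23 °C; H2O, 0 °C; argon throughout
Reagents that add atoms: none
Why: Fluoride cleavage of the two aryl silyl ethers and Lewis-acid cleavage of the six aryl methyl ethers by BBr3 are both non-basic, which the aryl lactones and the two epimerisable α-centres should tolerate, and the air-sensitive polyphenol is kept under argon.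

**Compound list**

1 | 5,7-dimethoxy-2H-chromen-2-one (5,7-dimethoxycoumarin) | O=c1ccc2c(OC)cc(OC)cc2o1 | starting material
2 | 4-methoxyphenylboronic acid | COc1ccc(cc1)B(O)O | starting material
3 | (4R)-5,7-dimethoxy-4-(4-methoxyphenyl)chroman-2-one | O=C1Oc2cc(OC)cc(OC)c2[C@@H](c2ccc(OC)cc2)C1 | intermediate
4 | ethyl bromoacetate | CCOC(=O)CBr | starting material
5 | ethyl 2-[(3S,4R)-5,7-dimethoxy-4-(4-methoxyphenyl)-2-oxochroman-3-yl]acetate (3,4-trans) | O=C1Oc2cc(OC)cc(OC)c2[C@@H](c2ccc(OC)cc2)[C@@H]1CC(=O)OCC | intermediate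
6 | ethyl 2-[(3R,4R)-5,7-dimethoxy-4-(4-methoxyphenyl)-2-oxochroman-3-yl]acetate (3,4-cis) | O=C1Oc2cc(OC)cc(OC)c2[C@@H](c2ccc(OC)cc2)[C@H]1CC(=O)OCC | intermediate
7 | ethyl 2-[(3R,4R)-2-hydroxy-5,7-dimethoxy-4-(4-methoxyphenyl)chroman-3-yl]acetate (lactol, C2 epimers) | OC1Oc2cc(OC)cc(OC)c2[C@@H](c2ccc(OC)cc2)[C@H]1CC(=O)OCC | intermediate
8 | (3aR,4R,9aR)-5,7-dimethoxy-4-(4-methoxyphenyl)-3,3a,4,9a-tetrahydro-2H-furo[2,3-b]chromen-2-one | O=C1O[C@H]2Oc3cc(OC)cc(OC)c3[C@@H](c3ccc(OC)cc3)[C@H]2C1 | intermediate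
9 | tert-butyl{[(3aS,4R,9aR)-5,7-dimethoxy-4-(4-methoxyphenyl)-3a,9a-dihydro-4H-furo[2,3-b]chromen-2-yl]oxy}dimethylsilane | CC(C)(C)[Si](C)(C)OC1O[C@H]2Oc3cc(OC)cc(OC)c3[C@@H](c3ccc(OC)cc3)[C@H]2C=1 | intermediate
10 | 1,2,3,4-tetramethoxybenzene | COc1ccc(OC)c(OC)c1OC | starting material
11 | 4-methoxybenzaldehyde | COc1ccc(C=O)cc1 | starting material
12 | (4-methoxyphenyl)(2,3,4,5-tetramethoxyphenyl)methanol (racemic) | COc1ccc(cc1)C(O)c1cc(OC)c(OC)c(OC)c1OC | intermediate
13 | (4-methoxyphenyl)(2,3,4,5-tetramethoxyphenyl)methyl acetate (racemic) | COc1ccc(cc1)C(OC(C)=O)c1cc(OC)c(OC)c(OC)c1OC | intermediate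
14 | (4,5-dimethoxy-3,6-dioxocyclohexa-1,4-dien-1-yl)(4-methoxyphenyl)methyl acetate (racemic) | COc1ccc(cc1)C(OC(C)=O)C1=CC(=O)C(OC)=C(OC)C1=O | intermediate
15 | (3S,3aS,4R,9aR)-3-[(R)-(4,5-dimethoxy-3,6-dioxocyclohexa-1,4-dien-1-yl)(4-methoxyphenyl)methyl]-5,7-dimethoxy-4-(4-methoxyphenyl)-3,3a,4,9a-tetrahydro-2H-furo[2,3-b]chromen-2-one | O=C1O[C@H]2Oc3cc(OC)cc(OC)c3[C@@H](c3ccc(OC)cc3)[C@H]2[C@@H]1[C@@H](C1=CC(=O)C(OC)=C(OC)C1=O)c1ccc(OC)cc1 | intermediate
16 | (3S,3'S,4R,4'R)-5'-(tert-butyldimethylsilyloxy)-8'-hydroxy-5,6',7,7'-tetramethoxy-4,4'-bis(4-methoxyphenyl)-2'-oxo-[3,3'-bichroman]-2-yl acetate (C2 epimers) | CC(=O)OC1Oc2cc(OC)cc(OC)c2[C@@H](c2ccc(OC)cc2)[C@H]1[C@H]1C(=O)Oc2c(O)c(OC)c(OC)c(O[Si](C)(C)C(C)(C)C)c2[C@H]1c1ccc(OC)cc1 | intermediate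
17 | (3S,3'S,4R,4'R)-5',8'-bis(tert-butyldimethylsilyloxy)-5,6',7,7'-tetramethoxy-4,4'-bis(4-methoxyphenyl)-2'-oxo-[3,3'-bichroman]-2-yl acetate (C2 epimers) | CC(=O)OC1Oc2cc(OC)cc(OC)c2[C@@H](c2ccc(OC)cc2)[C@H]1[C@H]1C(=O)Oc2c(O[Si](C)(C)C(C)(C)C)c(OC)c(OC)c(O[Si](C)(C)C(C)(C)C)c2[C@H]1c1ccc(OC)cc1 | intermediate
18 | (3S,3'S,4R,4'R)-5',8'-bis(tert-butyldimethylsilyloxy)-2-hydroxy-5,6',7,7'-tetramethoxy-4,4'-bis(4-methoxyphenyl)-[3,3'-bichroman]-2'-one (lactol, C2 epimers) | OC1Oc2cc(OC)cc(OC)c2[C@@H](c2ccc(OC)cc2)[C@H]1[C@H]1C(=O)Oc2c(O[Si](C)(C)C(C)(C)C)c(OC)c(OC)c(O[Si](C)(C)C(C)(C)C)c2[C@H]1c1ccc(OC)cc1 | intermediate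
19 | (3S,3'S,4R,4'R)-5',8'-bis(tert-butyldimethylsilyloxy)-5,6',7,7'-tetramethoxy-4,4'-bis(4-methoxyphenyl)-[3,3'-bichromane]-2,2'-dione | O=C1Oc2cc(OC)cc(OC)c2[C@@H](c2ccc(OC)cc2)[C@H]1[C@H]1C(=O)Oc2c(O[Si](C)(C)C(C)(C)C)c(OC)c(OC)c(O[Si](C)(C)C(C)(C)C)c2[C@H]1c1ccc(OC)cc1 | intermediate
20 | (3S,3'S,4R,4'R)-5',8'-dihydroxy-5,6',7,7'-tetramethoxy-4,4'-bis(4-methoxyphenyl)-[3,3'-bichromane]-2,2'-dione | O=C1Oc2cc(OC)cc(OC)c2[C@@H](c2ccc(OC)cc2)[C@H]1[C@H]1C(=O)Oc2c(O)c(OC)c(OC)c(O)c2[C@H]1c1ccc(OC)cc1 | intermediate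
21 | (3S,3'S,4R,4'R)-5,5',6',7,7',8'-hexahydroxy-4,4'-bis(4-hydroxyphenyl)-[3,3'-bichromane]-2,2'-dione | O=C1Oc2cc(O)cc(O)c2[C@@H](c2ccc(O)cc2)[C@H]1[C@H]1C(=O)Oc2c(O)c(O)c(O)c(O)c2[C@H]1c1ccc(O)cc1 | target

**Step count and risks**

Total steps: 11. Longest linear sequence: 8 steps (steps 1–5 and 9–11).

Step 9 (carries the label). What may go wrong: the Lewis acid may divert the ketene acetal to C-attack on the quinone ring, or the quinone may oxidise it by electron transfer. The carbonyl-oxygen addition may fail to follow the C–C bond formation. The C2 oxocarbenium ion may lose H3 to a 4H-chromene, and the facial discrimination at C4' may be poor. Fallback, from 9 and 13, returning at 18: the two bonds are made in separate known operations. Ketene acetal 9 is alkylated with the quinone-free acetate 13 (Me3SiOTf cat., CH2Cl2, −78 °C; Mukaiyama-type SN1 benzhydrylation) to give (3S,3aS,4R,9aR)-5,7-dimethoxy-4-(4-methoxyphenyl)-3-[(R)-(4-methoxyphenyl)(2,3,4,5-tetramethoxyphenyl)methyl]-3,3a,4,9a-tetrahydro-2H-furo[2,3-b]chromen-2-one F1. Oxidative demethylation with (NH4)2Ce(NO3)6 in MeCN/H2O then gives quinone 15, here isolated. Aqueous CF3CO2H in THF hydrolyses the acylal, and the freed carboxylic acid adds to the quinone CH (the conjugate addition known from oxidative lactonisation of dihydrocaffeic-type acids) to give the lactol hydroquinone (3S,3'S,4R,4'R)-2,5',8'-trihydroxy-5,6',7,7'-tetramethoxy-4,4'-bis(4-methoxyphenyl)-[3,3'-bichroman]-2'-one F2. Silylation (tBuMe2SiOTf, 2,6-lutidine) gives the tris-silyl ether (3S,3'S,4R,4'R)-2,5',8'-tris(tert-butyldimethylsilyloxy)-5,6',7,7'-tetramethoxy-4,4'-bis(4-methoxyphenyl)-[3,3'-bichroman]-2'-one F3. F3 enters step 10, where acid cleaves the anomeric silyl ether to lactol 18.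

Step 3. What may go wrong: protonation of the enolate may not be face-selective, or the cis lactone may re-equilibrate to the trans isomer through proton exchange. Fallback, from 3, returning at 6: the cis relation is made by hydrogenation. Lactone 3 undergoes aldol addition to ethyl glyoxylate (LiN(SiMe3)2, THF, −78 °C) to give ethyl 2-hydroxy-2-[(3R,4R)-5,7-dimethoxy-4-(4-methoxyphenyl)-2-oxochroman-3-yl]acetate F4 (carbinol epimers). Neutral dehydration (Martin sulfurane, CH2Cl2, 0 °C) gives ethyl (E)-2-[(4R)-5,7-dimethoxy-4-(4-methoxyphenyl)-2-oxochroman-3-ylidene]acetate F5. Hydrogenation (H2, palladium on carbon, EtOAc) should deliver hydrogen to the exocyclic double bond anti to the pseudoaxial C4 aryl group and give 6.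

Step 8. What may go wrong: the electron-rich benzhydryl acetate may be solvolysed or over-oxidised at the benzylic carbon in the acidic aqueous oxidant before the arene is oxidised. Fallback, from 12, returning at 14: the order is reversed. Carbinol 12 is oxidised with PhI(OCOCF3)2 in MeCN/H2O at 0 °C (hypervalent-iodine oxidative demethylation of a hydroquinone dimethyl ether) to 2-[hydroxy(4-methoxyphenyl)methyl]-5,6-dimethoxycyclohexa-2,5-diene-1,4-dione F6, whose benzylic position no longer ionises. F6 is acetylated without amine base (Ac2O, Sc(OTf)3 cat., MeCN, −20 °C) to give 14.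

**Further compounds**

F1 | step 9 | (3S,3aS,4R,9aR)-5,7-dimethoxy-4-(4-methoxyphenyl)-3-[(R)-(4-methoxyphenyl)(2,3,4,5-tetramethoxyphenyl)methyl]-3,3a,4,9a-tetrahydro-2H-furo[2,3-b]chromen-2-one | O=C1O[C@H]2Oc3cc(OC)cc(OC)c3[C@@H](c3ccc(OC)cc3)[C@H]2[C@@H]1[C@@H](c1cc(OC)c(OC)c(OC)c1OC)c1ccc(OC)cc1
F2 | step 9 | (3S,3'S,4R,4'R)-2,5',8'-trihydroxy-5,6',7,7'-tetramethoxy-4,4'-bis(4-methoxyphenyl)-[3,3'-bichroman]-2'-one (C2 epimers) | OC1Oc2cc(OC)cc(OC)c2[C@@H](c2ccc(OC)cc2)[C@H]1[C@H]1C(=O)Oc2c(O)c(OC)c(OC)c(O)c2[C@H]1c1ccc(OC)cc1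
F3 | step 9 | (3S,3'S,4R,4'R)-2,5',8'-tris(tert-butyldimethylsilyloxy)-5,6',7,7'-tetramethoxy-4,4'-bis(4-methoxyphenyl)-[3,3'-bichroman]-2'-one (C2 epimers) | CC(C)(C)[Si](C)(C)OC1Oc2cc(OC)cc(OC)c2[C@@H](c2ccc(OC)cc2)[C@H]1[C@H]1C(=O)Oc2c(O[Si](C)(C)C(C)(C)C)c(OC)c(OC)c(O[Si](C)(C)C(C)(C)C)c2[C@H]1c1ccc(OC)cc1
F4 | step 3 | ethyl 2-hydroxy-2-[(3R,4R)-5,7-dimethoxy-4-(4-methoxyphenyl)-2-oxochroman-3-yl]acetate (carbinol epimers) | O=C1Oc2cc(OC)cc(OC)c2[C@@H](c2ccc(OC)cc2)[C@@H]1C(O)C(=O)OCC
F5 | step 3 | ethyl (E)-2-[(4R)-5,7-dimethoxy-4-(4-methoxyphenyl)-2-oxochroman-3-ylidene]acetate | O=C1Oc2cc(OC)cc(OC)c2[C@@H](c2ccc(OC)cc2)/C1=C\C(=O)OCC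
F6 | step 8 | 2-[hydroxy(4-methoxyphenyl)methyl]-5,6-dimethoxycyclohexa-2,5-diene-1,4-dione (racemic) | COc1ccc(cc1)C(O)C1=CC(=O)C(OC)=C(OC)C1=O
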